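The route reads the 1,5-diketone O=C–Cb–Ca–CH2–C=O, which spans the two adjacent methyl-bearing quaternary carbons of the cyclopentane ring (Cb bears the enone carbonyl, Ca the CH2 arm), as the retro-aldol product of a cyclobutanol fused across the Ca–Cb bond. The key step oxidises one side-chain carbinol; the resulting 2-acylcyclobutanol opens by strain-driven retro-aldol cleavage and delivers, in one operation, the ynone carbonyl on Cb and the chain ketone beside the CH2 on Ca, with the cis-dimethyl pattern already locked. Its precursor is a cis-fused (1S,5S)-1,5-dimethylbicyclo[3.2.0]heptane carrying a tertiary alkynyl carbinol at C6 and, at C7, a hydroxyethyl arm ending in the (R)-chromene.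

Key step: step 15

Assumption: the (1R,2R)-diphosphine (step 8) is taken to induce the configuration drawn; should it induce the opposite sense, its mirror-image form is used and nothing else changes. The enantiomer of the pyrrolidine auxiliary (step 2) is chosen so that the (1S,5S) ketone 6 is formed.

Step 1
Reactants: 1 trans-2,5-dimethylpyrrolidine
Product: 2 1-(trans-2,5-dimethylpyrrolidin-1-yl)ethan-1-one
Conditions: AcCl, Et3N, CH2Cl2, 0 °C to rt
Reagents that add atoms: acetyl chloride, CC(=O)Cl
Why: N-acylation of a secondary amine by an acyl chloride with an amine base as HCl scavenger; the two stereocentres of the auxiliary are not touched.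

Step 2
Reactants: 2 1-(trans-2,5-dimethylpyrrolidin-1-yl)ethan-1-one, whichever enantiomer leads to the 1S,5S ketone; 3 1,2-dimethylcyclopentene
Product: 6 (1S,5S)-1,5-dimethylbicyclo[3.2.0]heptan-6-one, via keteniminium triflate 4 (not isolated), via cyclobutaniminium triflate 5 (not isolated)
Conditions: Tf2O, 2,6-di-tert-butyl-4-methylpyridine, 3 (2 equiv), ClCH2CH2Cl, -20 °C to 60 °C; then H2O, NaHCO3, rt (amine recovered by basic extraction)
Reagents that add atoms: water, O
Why: O-triflation of the amide and loss of triflic acid to the hindered pyridine give keteniminium ion 4, whose central carbon is attacked by the electron-rich alkene and closes to the four-membered iminium 5 (keteniminium–alkene [2+2] cycloaddition); addition is suprafacial on the ring alkene so the fusion is cis, the C2-symmetric pyrrolidine should let one methyl group disfavour one of the two orientations of the symmetric alkene and so set C1 and C5 together, and hydrolysis frees the ketone and the auxiliary.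

Step 3
Reactants: 7 4-methoxy-2-methylphenol
Product: 8 2-hydroxy-5-methoxy-3-methylbenzaldehyde
Conditions: MgCl2, Et3N, (CH2O)n, MeCN, reflux; then aq HCl
Reagents that add atoms: paraformaldehyde (formaldehyde unit), C=O
Why: Magnesium phenoxide-directed ortho-formylation (Casnati–Skattebøl reaction) delivers formaldehyde to the only free ortho position, and a second formaldehyde oxidises the benzylic alkoxide by hydride transfer.

Step 4
Reactants: 9 4-hydroxybutan-2-one
Product: 10 4-(tert-butyldimethylsilyloxy)butan-2-one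
Conditions: TBSCl, imidazole, CH2Cl2, 0 °C to rt
Reagents that add atoms: tert-butyldimethylsilyl chloride, CC(C)(C)[Si](C)(C)Cl
Why: Silylation of the primary alcohol under mild imidazole conditions should avoid beta-elimination to methyl vinyl ketone.

Step 5
Reactants: 10 4-(tert-butyldimethylsilyloxy)butan-2-one
Product: 11 methyl (E)-5-(tert-butyldimethylsilyloxy)-3-methylpent-2-enoate
Conditions: (MeO)2P(O)CH2CO2Me, NaH, THF, 0 °C to rt; chromatographic removal of the Z isomer
Reagents that add atoms: trimethyl phosphonoacetate, COC(=O)CP(=O)(OC)OC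
Why: Horner–Wadsworth–Emmons olefination of the methyl ketone should favour the E ester, in which the larger silyloxyethyl branch is trans to the ester, and the minor Z isomer is separable here or after step 6.

Step 6
Reactants: 11 methyl (E)-5-(tert-butyldimethylsilyloxy)-3-methylpent-2-enoate
Product: 12 (E)-5-(tert-butyldimethylsilyloxy)-3-methylpent-2-en-1-ol
Conditions: i-Bu2AlH (2.2 equiv), CH2Cl2, -78 °C; aq potassium sodium tartrate
Reagents that add atoms: none
Why: 1,2-Reduction of the enoate by two hydrides from the aluminium hydride at low temperature leaves the alkene geometry and the silyl ether intact.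

Step 7
Reactants: 12 (E)-5-(tert-butyldimethylsilyloxy)-3-methylpent-2-en-1-ol
Product: 13 (E)-5-(tert-butyldimethylsilyloxy)-3-methylpent-2-en-1-yl methyl carbonate
Conditions: ClCO2Me, pyridine, CH2Cl2, 0 °C
Reagents that add atoms: methyl chloroformate, COC(=O)Cl
Why: O-acylation of the allylic alcohol with a chloroformate gives the carbonate, an ionisable leaving group that releases its own base on ionisation.

Step 8
Reactants: 8 2-hydroxy-5-methoxy-3-methylbenzaldehyde; 13 (E)-5-(tert-butyldimethylsilyloxy)-3-methylpent-2-en-1-yl methyl carbonate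
Product: 14 2-{[(3R)-5-(tert-butyldimethylsilyloxy)-3-methylpent-1-en-3-yl]oxy}-5-methoxy-3-methylbenzaldehyde
Conditions: Pd2(dba)3·CHCl3 (2 mol %, zerovalent palladium source), (1R,2R)-N,N'-bis[2-(diphenylphosphino)benzoyl]cyclohexane-1,2-diamine (6 mol %), CH2Cl2, rt
Reagents that add atoms: none
Why: Tsuji–Trost asymmetric allylic O-alkylation, in which ionisation of the carbonate gives a π-allyl palladium complex and methoxide (after loss of CO2) that deprotonates the phenol, and the phenoxide attacks the more substituted allyl carbon inside the chiral pocket of the diphosphine, so the tertiary C–O stereocentre (R) is set by the ligand acting on the geometrically pure E substrate.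

Step 9
Reactants: 14 2-{[(3R)-5-(tert-butyldimethylsilyloxy)-3-methylpent-1-en-3-yl]oxy}-5-methoxy-3-methylbenzaldehyde
Product: 15 tert-butyl{[(3R)-3-(2-ethenyl-4-methoxy-6-methylphenoxy)-3-methylpent-4-en-1-yl]oxy}dimethylsilane
Conditions: Ph3PCH3Br, KOt-Bu, THF, 0 °C
Reagents that add atoms: methyltriphenylphosphonium bromide, C[P+](c1ccccc1)(c1ccccc1)c1ccccc1.[Br-]
Why: Wittig methylenation of a non-enolisable aryl aldehyde, under conditions that leave the tertiary allyl aryl ether and its stereocentre alone.

Step 10
Reactants: 15 tert-butyl{[(3R)-3-(2-ethenyl-4-methoxy-6-methylphenoxy)-3-methylpent-4-en-1-yl]oxy}dimethylsilane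
Product: 16 tert-butyl{2-[(2R)-6-methoxy-2,8-dimethyl-2H-chromen-2-yl]ethoxy}dimethylsilane
Conditions: second-generation Grubbs catalyst (5 mol %), CH2Cl2, 40 °C
Reagents that add atoms: none
Why: Ring-closing metathesis of the styrene with the monosubstituted vinyl group forms the six-membered pyran ring with loss of ethylene, and the quaternary stereocentre takes no part.

Step 11
Reactants: 16 tert-butyl{2-[(2R)-6-methoxy-2,8-dimethyl-2H-chromen-2-yl]ethoxy}dimethylsilane
Product: 17 2-[(2R)-6-methoxy-2,8-dimethyl-2H-chromen-2-yl]ethan-1-ol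
Conditions: Bu4NF, THF, 0 °C to rt
Reagents that add atoms: none
Why: Fluoride-induced cleavage of the primary silyl ether, driven by the strong Si–F bond, leaves the chromene untouched.

Step 12
Reactants: 17 2-[(2R)-6-methoxy-2,8-dimethyl-2H-chromen-2-yl]ethan-1-ol
Product: 18 [(2R)-6-methoxy-2,8-dimethyl-2H-chromen-2-yl]acetaldehyde
Conditions: Dess–Martin periodinane, NaHCO3, CH2Cl2, 0 °C to rt; crude aldehyde used at once
Reagents that add atoms: none
Why: Dess–Martin oxidation under bicarbonate buffering gives the beta-aryloxy aldehyde without the acid or base that would trigger elimination of the aryloxide and loss of configuration at chromene C2.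

Step 13
Reactants: 6 (1S,5S)-1,5-dimethylbicyclo[3.2.0]heptan-6-one; 18 [(2R)-6-methoxy-2,8-dimethyl-2H-chromen-2-yl]acetaldehyde
Product: 20 (1S,5S)-7-{1-hydroxy-2-[(2R)-6-methoxy-2,8-dimethyl-2H-chromen-2-yl]ethyl}-1,5-dimethylbicyclo[3.2.0]heptan-6-one (epimers at C7/carbinol carbon), via lithium enolate 19 (not isolated)
Conditions: LiN(i-Pr)2, THF, -78 °C, 6 (1.3 equiv); then 18, -78 °C; AcOH quench at -78 °C
Reagents that add atoms: none
Why: Directed aldol addition, in which the preformed lithium enolate (C7 is the only enolisable position because C5 is quaternary) should add to the aldehyde at -78 °C faster than it deprotonates it; the two new centres are not controlled and both are erased in step 15.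

Step 14
Reactants: 20 (1S,5S)-7-{1-hydroxy-2-[(2R)-6-methoxy-2,8-dimethyl-2H-chromen-2-yl]ethyl}-1,5-dimethylbicyclo[3.2.0]heptan-6-one; 21 2-methylbut-3-yn-2-ol
Product: 23 (1S,5S)-7-{1-hydroxy-2-[(2R)-6-methoxy-2,8-dimethyl-2H-chromen-2-yl]ethyl}-6-(3-hydroxy-3-methylbut-1-yn-1-yl)-1,5-dimethylbicyclo[3.2.0]heptan-6-ol (epimer mixture), via dilithium alkynolate 22 (not isolated)
Conditions: 21 (3.5 equiv), n-BuLi (7 equiv), THF, -78 to 0 °C; CeCl3 (3.5 equiv), -78 °C; then 20, -78 °C; aq NH4Cl
Reagents that add atoms: none
Why: 1,2-Addition of a weakly basic, strongly nucleophilic trivalent cerium acetylide to the strained and therefore electrophilic cyclobutanone carbonyl; the first equivalent turns the aldol hydroxyl into an alkoxide that should neither revert at -78 °C nor allow enolisation at C7, and the new carbinol centre is uncontrolled and erased in step 15.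

Step 15
Reactants: 23 (1S,5S)-7-{1-hydroxy-2-[(2R)-6-methoxy-2,8-dimethyl-2H-chromen-2-yl]ethyl}-6-(3-hydroxy-3-methylbut-1-yn-1-yl)-1,5-dimethylbicyclo[3.2.0]heptan-6-ol
Product: 25 1-[(1S,2S)-2-{3-[(2R)-6-methoxy-2,8-dimethyl-2H-chromen-2-yl]-2-oxopropyl}-1,2-dimethylcyclopentyl]-4-hydroxy-4-methylpent-2-yn-1-one, via acylcyclobutanol 24 (not isolated)
Conditions: Dess–Martin periodinane, NaHCO3, CH2Cl2, 0 °C to rt; silica gel, CH2Cl2, rt if 24 persists
Reagents that add atoms: none
Why: The periodinane oxidises the only secondary alcohol of 23 (both tertiary carbinols are inert) to the 7-acylcyclobutanol 24, a beta-hydroxy ketone whose hydroxyl-bearing carbon C6 and alpha carbon C7 are joined by a strained ring bond. Proton transfer from the C6 hydroxyl to the new carbonyl oxygen with cleavage of C6–C7 (retro-aldol) gives the ynone carbonyl on Cb and the enol of the chain ketone, which tautomerises so that C7 ends as the CH2 on Ca; release of the cyclobutane strain (about 26 kcal/mol) makes the opening irreversible. The closest known reaction type is the retro-aldol fragmentation of 2-acylcyclobutanols, the second stage of the De Mayo reaction, reached here without light. No ring is closed and no stereocentre is created: the four-membered ring opens, the three uncontrolled centres (C6, C7 and the carbinol carbon) become carbonyl or CH2 carbons, and the cis quaternary pair from step 2 is untouched. The step needs chemoselective oxidation, cleavage of one specific bond and near-neutral conditions; the substrate secures the first two because it has a single oxidisable alcohol and only C6–C7 lies between the cyclobutanol carbon and the new ketone, and the bicarbonate buffer secures the third, so the enol is protonated at C7 before an enolate can form at the CH2 next to chromene C2 and expel the aryloxide.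

Step 16
Reactants: 25 1-[(1S,2S)-2-{3-[(2R)-6-methoxy-2,8-dimethyl-2H-chromen-2-yl]-2-oxopropyl}-1,2-dimethylcyclopentyl]-4-hydroxy-4-methylpent-2-yn-1-one
Product: 26 (2Z)-1-[(1S,2S)-2-{3-[(2R)-6-methoxy-2,8-dimethyl-2H-chromen-2-yl]-2-oxopropyl}-1,2-dimethylcyclopentyl]-4-hydroxy-4-methylpent-2-en-1-one (CNP0137762.2)
Conditions: H2 (1 atm, stopped at 1 equiv), Pd/CaCO3 poisoned with Pb(OAc)2, quinoline, EtOAc, 0 °C to rt
Reagents that add atoms: none
Why: Syn semihydrogenation, in which both hydrogens are delivered from the poisoned palladium surface to the strongly adsorbed alkyne to give the Z enone, and stopping at one equivalent should spare the chromene C3=C4 bond and the product alkene.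

Compound list
1 | trans-2,5-dimethylpyrrolidine (one enantiomer; the SMILES of 1, 2, 4 and 5 omit its stereocentres) | N1C(C)CCC1C | starting material
2 | 1-(trans-2,5-dimethylpyrrolidin-1-yl)ethan-1-one | CC(=O)N1C(C)CCC1C | intermediate
3 | 1,2-dimethylcyclopentene | CC1=C(C)CCC1 | starting material
4 | N-ethenylidene-trans-2,5-dimethylpyrrolidinium triflate (keteniminium salt, not isolated) | C=C=[N+]1C(C)CCC1C.[O-]S(=O)(=O)C(F)(F)F | intermediate
5 | N-[(1S,5S)-1,5-dimethylbicyclo[3.2.0]heptan-6-ylidene]-trans-2,5-dimethylpyrrolidinium triflate (not isolated) | C1(=[N+]2C(C)CCC2C)C[C@]3(C)CCC[C@]13C.[O-]S(=O)(=O)C(F)(F)F | intermediate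
6 | (1S,5S)-1,5-dimethylbicyclo[3.2.0]heptan-6-one, cis-fused | O=C1C[C@]2(C)CCC[C@]12C | intermediate
7 | 4-methoxy-2-methylphenol | COc1ccc(O)c(C)c1 | starting material
8 | 2-hydroxy-5-methoxy-3-methylbenzaldehyde | COc1cc(C)c(O)c(C=O)c1 | intermediate
9 | 4-hydroxybutan-2-one | CC(=O)CCO | starting material
10 | 4-(tert-butyldimethylsilyloxy)butan-2-one | CC(=O)CCO[Si](C)(C)C(C)(C)C | intermediate
11 | methyl (E)-5-(tert-butyldimethylsilyloxy)-3-methylpent-2-enoate | COC(=O)/C=C(\C)CCO[Si](C)(C)C(C)(C)C | intermediate
12 | (E)-5-(tert-butyldimethylsilyloxy)-3-methylpent-2-en-1-ol | OC/C=C(\C)CCO[Si](C)(C)C(C)(C)C | intermediate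
13 | (E)-5-(tert-butyldimethylsilyloxy)-3-methylpent-2-en-1-yl methyl carbonate | COC(=O)OC/C=C(\C)CCO[Si](C)(C)C(C)(C)C | intermediate
14 | 2-{[(3R)-5-(tert-butyldimethylsilyloxy)-3-methylpent-1-en-3-yl]oxy}-5-methoxy-3-methylbenzaldehyde | C=C[C@@](C)(CCO[Si](C)(C)C(C)(C)C)Oc1c(C)cc(OC)cc1C=O | intermediate
15 | tert-butyl{[(3R)-3-(2-ethenyl-4-methoxy-6-methylphenoxy)-3-methylpent-4-en-1-yl]oxy}dimethylsilane | C=C[C@@](C)(CCO[Si](C)(C)C(C)(C)C)Oc1c(C)cc(OC)cc1C=C | intermediate
16 | tert-butyl{2-[(2R)-6-methoxy-2,8-dimethyl-2H-chromen-2-yl]ethoxy}dimethylsilane | COc1cc(C)c2c(c1)C=C[C@@](C)(CCO[Si](C)(C)C(C)(C)C)O2 | intermediate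
17 | 2-[(2R)-6-methoxy-2,8-dimethyl-2H-chromen-2-yl]ethan-1-ol | COc1cc(C)c2c(c1)C=C[C@@](C)(CCO)O2 | intermediate
18 | [(2R)-6-methoxy-2,8-dimethyl-2H-chromen-2-yl]acetaldehyde | COc1cc(C)c2c(c1)C=C[C@@](C)(CC=O)O2 | intermediate
19 | lithium (1S,5S)-1,5-dimethylbicyclo[3.2.0]hept-6-en-6-olate (not isolated) | [Li]OC1=C[C@]2(C)CCC[C@]12C | intermediate
20 | (1S,5S)-7-{1-hydroxy-2-[(2R)-6-methoxy-2,8-dimethyl-2H-chromen-2-yl]ethyl}-1,5-dimethylbicyclo[3.2.0]heptan-6-one, C7 and carbinol carbon unspecified | COc1cc(C)c2c(c1)C=C[C@@](C)(CC(O)C3C(=O)[C@@]4(C)CCC[C@@]34C)O2 | intermediate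
21 | 2-methylbut-3-yn-2-ol | C#CC(C)(C)O | starting material
22 | dilithium salt of 2-methylbut-3-yn-2-ol, acetylide and alkoxide (not isolated) | [Li]C#CC(C)(C)O[Li] | intermediate
23 | (1S,5S)-7-{1-hydroxy-2-[(2R)-6-methoxy-2,8-dimethyl-2H-chromen-2-yl]ethyl}-6-(3-hydroxy-3-methylbut-1-yn-1-yl)-1,5-dimethylbicyclo[3.2.0]heptan-6-ol, C6, C7 and carbinol carbon unspecified | COc1cc(C)c2c(c1)C=C[C@@](C)(CC(O)C3C(O)(C#CC(C)(C)O)[C@@]4(C)CCC[C@@]34C)O2 | intermediate
24 | 1-[(1S,5S)-6-hydroxy-6-(3-hydroxy-3-methylbut-1-yn-1-yl)-1,5-dimethylbicyclo[3.2.0]heptan-7-yl]-2-[(2R)-6-methoxy-2,8-dimethyl-2H-chromen-2-yl]ethan-1-one, C6 and C7 unspecified (not isolated) | COc1cc(C)c2c(c1)C=C[C@@](C)(CC(=O)C3C(O)(C#CC(C)(C)O)[C@@]4(C)CCC[C@@]34C)O2 | intermediate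
25 | 1-[(1S,2S)-2-{3-[(2R)-6-methoxy-2,8-dimethyl-2H-chromen-2-yl]-2-oxopropyl}-1,2-dimethylcyclopentyl]-4-hydroxy-4-methylpent-2-yn-1-one | COc1cc(C)c2c(c1)C=C[C@@](C)(CC(=O)C[C@]1(C)CCC[C@]1(C)C(=O)C#CC(C)(C)O)O2 | intermediate
26 | (2Z)-1-[(1S,2S)-2-{3-[(2R)-6-methoxy-2,8-dimethyl-2H-chromen-2-yl]-2-oxopropyl}-1,2-dimethylcyclopentyl]-4-hydroxy-4-methylpent-2-en-1-one | COc1cc(C)c2c(c1)C=C[C@@](C)(CC(=O)C[C@]1(C)CCC[C@]1(C)C(=O)/C=C\C(C)(C)O)O2 | target

Total step count: 16.
Longest linear sequence: 13 steps (steps 4 to 16, from 4-hydroxybutan-2-one).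

Steps most likely to fail

Step 2. The auxiliary may discriminate poorly between the two orientations of a symmetric tetrasubstituted alkene, and the tertiary cation may lose a proton instead of closing the ring. The fallback sets out from 3. Dichloroketene, generated from Cl3CCOCl with Zn(Cu) and POCl3 in Et2O, should add across the alkene to give racemic cis-7,7-dichloro-1,5-dimethylbicyclo[3.2.0]heptan-6-one F1. Reductive dechlorination with Zn in AcOH should give racemic cis-1,5-dimethylbicyclo[3.2.0]heptan-6-one F2. Addition of lithiated (S)-N,S-dimethyl-S-phenylsulfoximine (n-BuLi, THF, -78 °C) should give diastereomeric beta-hydroxysulfoximines that are separable on silica. The diastereomer derived from the (1S,5S) ketone, (1S,5S)-1,5-dimethyl-6-{[(S)-N-methyl-S-phenylsulfonimidoyl]methyl}bicyclo[3.2.0]heptan-6-ol F3, is heated in toluene at 110 °C, where it reverts to the sulfoximine and the ketone. The route is rejoined at compound 6.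

Step 8. The doubly ortho-substituted, hydrogen-bonded phenoxide may attack slowly or at the unsubstituted allyl terminus, and reversible ionisation of the product may erode the enantioselectivity. The fallback sets out from 12 and 7. MnO2 in CH2Cl2 should oxidise 12 to (E)-5-(tert-butyldimethylsilyloxy)-3-methylpent-2-enal F4. Condensation of F4 with phenol 7 (PhB(OH)2, catalytic AcOH, toluene, reflux with removal of water) should proceed through an ortho-quinone methide and oxa-6π electrocyclisation to give racemic tert-butyl{2-[6-methoxy-2,8-dimethyl-2H-chromen-2-yl]ethoxy}dimethylsilane F5. Preparative chromatography on a chiral stationary phase then separates the enantiomers, and the R enantiomer is compound 16, where the route is rejoined. Steps 3 and 7 to 10 are then not needed.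

Step 14. The metal aldolate may revert to enolate and aldehyde, or the acetylide may enolise C7 instead of adding to the hindered C6 carbonyl. The fallback sets out from 20. Silylation (Et3SiCl, imidazole, DMF, 0 °C) should give the triethylsilyl ether of 20 F6, which cannot revert. Addition of the same trivalent cerium acetylide from 21 (n-BuLi, CeCl3, THF, -78 °C) should give the triethylsilyl ether of 23 F7. Buffered desilylation (HF·pyridine, pyridine, THF, 0 °C) then frees the secondary alcohol, and the route is rejoined at compound 23.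

Further compounds
F1 | step 2 | racemic cis-7,7-dichloro-1,5-dimethylbicyclo[3.2.0]heptan-6-one | O=C1C(Cl)(Cl)C2(C)CCCC12C
F2 | step 2 | racemic cis-1,5-dimethylbicyclo[3.2.0]heptan-6-one | O=C1CC2(C)CCCC12C
F3 | step 2 | (1S,5S)-1,5-dimethyl-6-{[(S)-N-methyl-S-phenylsulfonimidoyl]methyl}bicyclo[3.2.0]heptan-6-ol, C6 unspecified | OC1(C[S@@](=O)(=NC)c2ccccc2)C[C@]3(C)CCC[C@]13C
F4 | step 8 | (E)-5-(tert-butyldimethylsilyloxy)-3-methylpent-2-enal | O=C/C=C(\C)CCO[Si](C)(C)C(C)(C)C
F5 | step 8 | racemic tert-butyl{2-[6-methoxy-2,8-dimethyl-2H-chromen-2-yl]ethoxy}dimethylsilane | COc1cc(C)c2c(c1)C=CC(C)(CCO[Si](C)(C)C(C)(C)C)O2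
F6 | step 14 | triethylsilyl ether of 20 at the aldol hydroxyl | COc1cc(C)c2c(c1)C=C[C@@](C)(CC(O[Si](CC)(CC)CC)C3C(=O)[C@@]4(C)CCC[C@@]34C)O2
F7 | step 14 | triethylsilyl ether of 23 at the secondary hydroxyl | COc1cc(C)c2c(c1)C=C[C@@](C)(CC(O[Si](CC)(CC)CC)C3C(O)(C#CC(C)(C)O)[C@@]4(C)CCC[C@@]34C)O2
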